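**Plan**

1. Retrosynthetic cuts (target numbered O1, C2, C3, C4, C4a, C5, C6, C7, C8, C8a): O1–C8a of the dihydropyranone (last, key step); C6–prenyl (dearomatising allylation); C8–CH(Ph) (conjugate addition that also ties the CH(Ph)CH2CO2H arm to the oxygen on C8a as a temporary δ-lactone); C4a–acyl and C6–CH2(cyclobutyl) (two directed lithiations of MOM-protected phloroglucinol).
2. Forward order: the cyclobutylmethyl and 3-silyloxyacyl groups go onto the phloroglucinol ring, the lactone ring is annulated, the benzene ring is dearomatised by prenylation, and last the pyranone ring closes as the lactone ring opens.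
3. Enabling feature: in the dearomatised carbocycle C8a (between C8 and C4a, para to quaternary C6) is the β-carbon of the side-chain enone and of the ring dienone, and it carries the acyloxy oxygen of the six-membered enol lactone. The side-chain hydroxyl adds there and the target's own carboxylate leaves.
4. Stereochemistry: the cyclobutane comes from (1S,5S)-verbenone; C2/C3 from ethyl (R)-3-hydroxybutanoate by Fráter–Seebach anti methylation; the benzylic centre from (S)-diarylprolinol silyl ether iminium catalysis; C6 is relayed from the benzylic centre through the pseudo-axial phenyl group and the peri silyl ether.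

Key step: step 16

Assumption: commercial (1S,5S)-(−)-verbenone is not enantiopure, so crystalline acid 2 is recrystallised to full enantiopurity before it is carried on.

**Route**

Step 1
Reactants: 1 (1S,5S)-(−)-verbenone
Product: 2 (1S,3R)-3-acetyl-2,2-dimethylcyclobutane-1-carboxylic acid (cis-pinononic acid)
Conditions: RuCl3·xH2O (cat.), NaIO4 (4.2 equiv), CCl4/MeCN/H2O, rt
Reagents that add atoms: sodium periodate, [Na+].[O-]I(=O)(=O)=O; water, O
Why: RuO4 formed in situ cleaves the enone C=C and the α-keto acid loses CO2 (Sharpless RuCl3/NaIO4 oxidative cleavage), leaving both bridgehead stereocentres untouched as the cis-1,3-disubstituted cyclobutane.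

Step 2
Reactants: 2 (1S,3R)-3-acetyl-2,2-dimethylcyclobutane-1-carboxylic acid
Product: 3 (1S,3S)-2,2-dimethyl-3-(prop-1-en-2-yl)cyclobutane-1-carboxylic acid
Conditions: Ph3PCH3Br (2.6 equiv), KOt-Bu (2.5 equiv), THF, 0 °C → rt
Reagents that add atoms: methyltriphenylphosphonium bromide, C[P+](c1ccccc1)(c1ccccc1)c1ccccc1.[Br-]
Why: Wittig methylenation of the methyl ketone runs on the potassium carboxylate, which shields C-1 from enolisation, so the cis ring configuration should be kept (the new C-3 descriptor only reflects changed CIP priorities).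

Step 3
Reactants: 3 (1S,3S)-2,2-dimethyl-3-(prop-1-en-2-yl)cyclobutane-1-carboxylic acid
Product: 4 [(1S,3S)-2,2-dimethyl-3-(prop-1-en-2-yl)cyclobutyl]methanol
Conditions: LiAlH4, Et2O, 0 °C → rt
Reagents that add atoms: none
Why: LiAlH4 reduction of the acid to the primary alcohol touches neither stereocentre nor the 1,1-disubstituted alkene.

Step 4
Reactants: 4 [(1S,3S)-2,2-dimethyl-3-(prop-1-en-2-yl)cyclobutyl]methanol
Product: 5 [(1S,3S)-2,2-dimethyl-3-(prop-1-en-2-yl)cyclobutyl]methyl trifluoromethanesulfonate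
Conditions: Tf2O, pyridine, CH2Cl2, −78 → −30 °C; cold filtration through silica (pentane); used at once
Reagents that add atoms: trifluoromethanesulfonic anhydride, O=S(=O)(OS(=O)(=O)C(F)(F)F)C(F)(F)F
Why: O-sulfonylation at low temperature gives a triflate reactive enough for SN2 at a β-branched primary carbon, and immediate use should avoid ionisation of the cyclobutylcarbinyl system.

Step 5
Reactants: 6 ethyl (R)-3-hydroxybutanoate
Product: 8 ethyl (2R,3R)-3-hydroxy-2-methylbutanoate, via dilithium alkoxide-enolate 7 (not isolated)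
Conditions: LiN(i-Pr)2 (2.2 equiv), THF, −50 → −20 °C; MeI, DMPU, −78 → 0 °C
Reagents that add atoms: iodomethane, CI
Why: Fráter–Seebach alkylation, in which the chelated dilithium alkoxide-enolate is methylated on the face opposite the C-3 methyl group, sets the new C-2 centre anti (2R,3R).

Step 6
Reactants: 8 ethyl (2R,3R)-3-hydroxy-2-methylbutanoate
Product: 9 ethyl (2R,3R)-3-[(tert-butyldimethylsilyl)oxy]-2-methylbutanoate
Conditions: TBSCl, imidazole, DMF, rt
Reagents that add atoms: tert-butyldimethylsilyl chloride, CC(C)(C)[Si](C)(C)Cl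
Why: Corey silylation protects the secondary alcohol for the organolithium step.

Step 7
Reactants: 9 ethyl (2R,3R)-3-[(tert-butyldimethylsilyl)oxy]-2-methylbutanoate
Product: 10 (2R,3R)-3-[(tert-butyldimethylsilyl)oxy]-N-methoxy-N,2-dimethylbutanamide
Conditions: MeNH(OMe)·HCl, i-PrMgCl, THF, −20 → 0 °C
Reagents that add atoms: N,O-dimethylhydroxylamine hydrochloride, CNOC.Cl
Why: Direct ester-to-Weinreb-amide conversion with the magnesium amide at low temperature, conditions under which the α-stereocentre of β-silyloxy esters is expected to survive.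

Step 8
Reactants: 11 phloroglucinol
Product: 12 1,3,5-tris(methoxymethoxy)benzene
Conditions: NaH, MOMCl, DMF, 0 °C → rt
Reagents that add atoms: chloromethyl methyl ether, COCCl
Why: Williamson-type O-alkylation gives the tris-MOM ether whose oxygen atoms direct the two later ortho-lithiations.

Step 9
Reactants: 12 1,3,5-tris(methoxymethoxy)benzene; 5 [(1S,3S)-2,2-dimethyl-3-(prop-1-en-2-yl)cyclobutyl]methyl trifluoromethanesulfonate
Product: 14 2-{[(1R,3S)-2,2-dimethyl-3-(prop-1-en-2-yl)cyclobutyl]methyl}-1,3,5-tris(methoxymethoxy)benzene, via aryllithium 13 (not isolated)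
Conditions: n-BuLi, THF, 0 °C; then 5, −78 → 0 °C
Reagents that add atoms: none
Why: Directed ortho-metalation between two MOM ethers followed by SN2 alkylation of the aryllithium with the primary triflate joins the cyclobutane without touching its stereocentres.

Step 10
Reactants: 14 2-{[(1R,3S)-2,2-dimethyl-3-(prop-1-en-2-yl)cyclobutyl]methyl}-1,3,5-tris(methoxymethoxy)benzene; 10 (2R,3R)-3-[(tert-butyldimethylsilyl)oxy]-N-methoxy-N,2-dimethylbutanamide
Product: 16 (2R,3R)-3-[(tert-butyldimethylsilyl)oxy]-1-[3-{[(1R,3S)-2,2-dimethyl-3-(prop-1-en-2-yl)cyclobutyl]methyl}-2,4,6-tris(methoxymethoxy)phenyl]-2-methylbutan-1-one, via aryllithium 15 (not isolated)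
Conditions: n-BuLi, THF, 0 °C; then 10, −78 → 0 °C; aq. NH4Cl
Reagents that add atoms: none
Why: A second directed ortho-metalation (the two remaining ring positions are equivalent) and Weinreb acylation stops at the ketone through the chelated tetrahedral intermediate, carrying both chain stereocentres over.

Step 11
Reactants: 16 the tris-MOM aryl ketone
Product: 17 (2R,3R)-3-[(tert-butyldimethylsilyl)oxy]-1-[3-{[(1R,3S)-2,2-dimethyl-3-(prop-1-en-2-yl)cyclobutyl]methyl}-2,4,6-trihydroxyphenyl]-2-methylbutan-1-one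
Conditions: TMSOTf, 2,2′-bipyridyl, MeCN, 0 °C → rt; then H2O
Reagents that add atoms: none
Why: TMSOTf/2,2′-bipyridyl turns aryl MOM ethers into aryl trimethylsilyl ethers that hydrolyse on work-up, a non-acidic cleavage that should spare the secondary TBS ether, the ketone α-centre and the isopropenylcyclobutane.

Step 12
Reactants: 17 the 2,4,6-trihydroxyphenyl ketone
Product: 18 (2R,3R)-3-[(tert-butyldimethylsilyl)oxy]-1-[3-{[(1R,3S)-2,2-dimethyl-3-(prop-1-en-2-yl)cyclobutyl]methyl}-2,6-dihydroxy-4-(triisopropylsilyloxy)phenyl]-2-methylbutan-1-one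
Conditions: TIPSCl (1.05 equiv), imidazole, DMF, 0 °C → rt
Reagents that add atoms: triisopropylsilyl chloride, CC(C)[Si](Cl)(C(C)C)C(C)C
Why: The 4-hydroxyl para to the ketone is the most acidic and is not hydrogen-bonded to the carbonyl group, so monosilylation should occur there and keep this oxygen out of the later lactol formation.

Step 13
Reactants: 18 the 4-silyloxy-2,6-dihydroxyphenyl ketone; 19 (E)-cinnamaldehyde
Product: 20 (4S)-8-[(2R,3R)-3-[(tert-butyldimethylsilyl)oxy]-2-methylbutanoyl]-6-{[(1R,3S)-2,2-dimethyl-3-(prop-1-en-2-yl)cyclobutyl]methyl}-4-phenyl-5-(triisopropylsilyloxy)chromane-2,7-diol (mixture of C-2 anomers)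
Conditions: 19 (1.5 equiv), (S)-2-[diphenyl(trimethylsilyloxy)methyl]pyrrolidine (20 mol %), PhCO2H (20 mol %), toluene, rt
Reagents that add atoms: none
Why: Iminium-catalysed Friedel–Crafts conjugate addition of the only free ring CH, then hemiacetal formation with the adjacent free hydroxyl; the arene adds to the iminium face not covered by the CPh2OTMS group of the (S)-catalyst (the same sense as nitromethane and malonate additions), which sets the benzylic centre as 4S.

Step 14
Reactants: 20 the lactol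
Product: 21 (4S)-8-[(2R,3R)-3-[(tert-butyldimethylsilyl)oxy]-2-methylbutanoyl]-6-{[(1R,3S)-2,2-dimethyl-3-(prop-1-en-2-yl)cyclobutyl]methyl}-7-hydroxy-4-phenyl-5-(triisopropylsilyloxy)chroman-2-one
Conditions: Ag2CO3 on Celite, toluene, 80 °C
Reagents that add atoms: none
Why: Fétizon oxidation is selective for the lactol and should give the dihydrocoumarin lactone without touching the alkene, the chelated phenol or the silyl ethers.

Step 15
Reactants: 21 the dihydrocoumarin lactone
Product: 22 (4S,6S)-8-[(2R,3R)-3-[(tert-butyldimethylsilyl)oxy]-2-methylbutanoyl]-6-{[(1R,3S)-2,2-dimethyl-3-(prop-1-en-2-yl)cyclobutyl]methyl}-6-(3-methylbut-2-en-1-yl)-4-phenyl-5-(triisopropylsilyloxy)-3,4-dihydro-2H-chromene-2,7(6H)-dione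
Conditions: Pd(PPh3)4 (5 mol %), tert-butyl (3-methylbut-2-en-1-yl) carbonate (1.5 equiv), THF, 0 °C → rt
Reagents that add atoms: tert-butyl (3-methylbut-2-en-1-yl) carbonate, CC(C)=CCOC(=O)OC(C)(C)C
Why: Tsuji–Trost dearomatising allylation, in which zerovalent palladium ionises the carbonate and the chelated 7-phenoxide attacks the unsubstituted terminus of the π-prenyl complex through C-6 (any aryl prenyl ether re-ionises); because the pseudo-axial 4-phenyl group pushes the 5-silyloxy group to the opposite ring face, the electrophile should enter on the phenyl face and set C-6 as S.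

Step 16
Reactants: 22 the dearomatised silyl dienol ether lactone
Product: 24 (3S)-3-[(2R,3R,6R)-6-{[(1R,3S)-2,2-dimethyl-3-(prop-1-en-2-yl)cyclobutyl]methyl}-5-hydroxy-2,3-dimethyl-6-(3-methylbut-2-en-1-yl)-4,7-dioxo-3,4,6,7-tetrahydro-2H-chromen-8-yl]-3-phenylpropanoic acid, via hydroxy enol lactone 23 (not isolated)
Conditions: HF·pyridine, pyridine, THF, 0 → 40 °C
Reagents that add atoms: none
Why: HF·pyridine removes the dienyl triisopropylsilyl and the secondary tert-butyldimethylsilyl groups to give 23, whose C-8a is the β-carbon of an alkylidene 1,3-dicarbonyl unit (side-chain ketone and C-7 ketone on C-8) and of the vinylogous acid through C-4a, and bears the enol-lactone oxygen as a leaving group. The freed hydroxyl adds to C-8a and the ketal-type enolate expels the lactone carboxylate, so the pyranone ring closes while the lactone ring opens to the free propanoic acid and the core settles into the enolised triketone of the target. The closest known reaction type is addition–elimination at β-oxygenated enones (vinylogous transesterification, as in ring-opening/ring-closing exchange of 3-acylchromones with oxygen nucleophiles). The pyranone ring closes in the 6-endo-trig mode. No stereocentre is formed: C-2 keeps its configuration because its C–O bond is not broken, C-3 comes from 8 and trans-2,3-dimethyl is also the thermodynamically preferred arrangement, and C-4 and C-6 of 22 are untouched (their descriptors change only through renumbering and CIP priorities). The step needs closure at C-8a in preference to C-7 and to attack at the lactone carbonyl: only C-8a carries a leaving group (addition at the C-7 carbonyl can give only a reversible hemiketal), and attack at the lactone carbonyl would need an eight-membered transition state.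

**Compound list**

1 | (1S,5S)-(−)-verbenone | CC1=CC(=O)[C@H]2C[C@@H]1C2(C)C | starting material
2 | (1S,3R)-3-acetyl-2,2-dimethylcyclobutane-1-carboxylic acid | CC(=O)[C@@H]1C[C@H](C(=O)O)C1(C)C | intermediate
3 | (1S,3S)-2,2-dimethyl-3-(prop-1-en-2-yl)cyclobutane-1-carboxylic acid | C=C(C)[C@@H]1C[C@H](C(=O)O)C1(C)C | intermediate
4 | [(1S,3S)-2,2-dimethyl-3-(prop-1-en-2-yl)cyclobutyl]methanol | C=C(C)[C@@H]1C[C@H](CO)C1(C)C | intermediate
5 | [(1S,3S)-2,2-dimethyl-3-(prop-1-en-2-yl)cyclobutyl]methyl trifluoromethanesulfonate | C=C(C)[C@@H]1C[C@H](COS(=O)(=O)C(F)(F)F)C1(C)C | intermediate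
6 | ethyl (R)-3-hydroxybutanoate | O[C@H](C)CC(=O)OCC | starting material
7 | dilithium alkoxide-enolate of 6 | [Li]O[C@H](C)C=C(O[Li])OCC | intermediate
8 | ethyl (2R,3R)-3-hydroxy-2-methylbutanoate | O[C@H](C)[C@@H](C)C(=O)OCC | intermediate
9 | ethyl (2R,3R)-3-[(tert-butyldimethylsilyl)oxy]-2-methylbutanoate | CC(C)(C)[Si](C)(C)O[C@H](C)[C@@H](C)C(=O)OCC | intermediate
10 | (2R,3R)-3-[(tert-butyldimethylsilyl)oxy]-N-methoxy-N,2-dimethylbutanamide | CC(C)(C)[Si](C)(C)O[C@H](C)[C@@H](C)C(=O)N(C)OC | intermediate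
11 | phloroglucinol | Oc1cc(O)cc(O)c1 | starting material
12 | 1,3,5-tris(methoxymethoxy)benzene | COCOc1cc(OCOC)cc(OCOC)c1 | intermediate
13 | 2,4,6-tris(methoxymethoxy)phenyllithium | [Li]c1c(OCOC)cc(OCOC)cc1OCOC | intermediate
14 | 2-{[(1R,3S)-2,2-dimethyl-3-(prop-1-en-2-yl)cyclobutyl]methyl}-1,3,5-tris(methoxymethoxy)benzene | COCOc1cc(OCOC)c(C[C@H]2C[C@@H](C(C)=C)C2(C)C)c(OCOC)c1 | intermediate
15 | aryllithium from 14 (lithium between two MOM ethers, meta to the cyclobutylmethyl group) | [Li]c1c(OCOC)cc(OCOC)c(C[C@H]2C[C@@H](C(C)=C)C2(C)C)c1OCOC | intermediate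
16 | (2R,3R)-3-[(tert-butyldimethylsilyl)oxy]-1-[3-{[(1R,3S)-2,2-dimethyl-3-(prop-1-en-2-yl)cyclobutyl]methyl}-2,4,6-tris(methoxymethoxy)phenyl]-2-methylbutan-1-one | COCOc1cc(OCOC)c(C[C@H]2C[C@@H](C(C)=C)C2(C)C)c(OCOC)c1C(=O)[C@H](C)[C@@H](C)O[Si](C)(C)C(C)(C)C | intermediate
17 | (2R,3R)-3-[(tert-butyldimethylsilyl)oxy]-1-[3-{[(1R,3S)-2,2-dimethyl-3-(prop-1-en-2-yl)cyclobutyl]methyl}-2,4,6-trihydroxyphenyl]-2-methylbutan-1-one | Oc1cc(O)c(C[C@H]2C[C@@H](C(C)=C)C2(C)C)c(O)c1C(=O)[C@H](C)[C@@H](C)O[Si](C)(C)C(C)(C)C | intermediate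
18 | (2R,3R)-3-[(tert-butyldimethylsilyl)oxy]-1-[3-{[(1R,3S)-2,2-dimethyl-3-(prop-1-en-2-yl)cyclobutyl]methyl}-2,6-dihydroxy-4-(triisopropylsilyloxy)phenyl]-2-methylbutan-1-one | Oc1cc(O[Si](C(C)C)(C(C)C)C(C)C)c(C[C@H]2C[C@@H](C(C)=C)C2(C)C)c(O)c1C(=O)[C@H](C)[C@@H](C)O[Si](C)(C)C(C)(C)C | intermediate
19 | (E)-cinnamaldehyde | O=C/C=C/c1ccccc1 | starting material
20 | (4S)-8-[(2R,3R)-3-[(tert-butyldimethylsilyl)oxy]-2-methylbutanoyl]-6-{[(1R,3S)-2,2-dimethyl-3-(prop-1-en-2-yl)cyclobutyl]methyl}-4-phenyl-5-(triisopropylsilyloxy)chromane-2,7-diol (anomers at C-2) | OC1C[C@@H](c2ccccc2)c2c(O[Si](C(C)C)(C(C)C)C(C)C)c(C[C@H]3C[C@@H](C(C)=C)C3(C)C)c(O)c(C(=O)[C@H](C)[C@@H](C)O[Si](C)(C)C(C)(C)C)c2O1 | intermediate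
21 | (4S)-8-[(2R,3R)-3-[(tert-butyldimethylsilyl)oxy]-2-methylbutanoyl]-6-{[(1R,3S)-2,2-dimethyl-3-(prop-1-en-2-yl)cyclobutyl]methyl}-7-hydroxy-4-phenyl-5-(triisopropylsilyloxy)chroman-2-one | O=C1C[C@@H](c2ccccc2)c2c(O[Si](C(C)C)(C(C)C)C(C)C)c(C[C@H]3C[C@@H](C(C)=C)C3(C)C)c(O)c(C(=O)[C@H](C)[C@@H](C)O[Si](C)(C)C(C)(C)C)c2O1 | intermediate
22 | (4S,6S)-8-[(2R,3R)-3-[(tert-butyldimethylsilyl)oxy]-2-methylbutanoyl]-6-{[(1R,3S)-2,2-dimethyl-3-(prop-1-en-2-yl)cyclobutyl]methyl}-6-(3-methylbut-2-en-1-yl)-4-phenyl-5-(triisopropylsilyloxy)-3,4-dihydro-2H-chromene-2,7(6H)-dione | O=C1C[C@@H](c2ccccc2)C2=C(O[Si](C(C)C)(C(C)C)C(C)C)[C@](CC=C(C)C)(C[C@H]3C[C@@H](C(C)=C)C3(C)C)C(=O)C(C(=O)[C@H](C)[C@@H](C)O[Si](C)(C)C(C)(C)C)=C2O1 | intermediate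
23 | (4S,6S)-6-{[(1R,3S)-2,2-dimethyl-3-(prop-1-en-2-yl)cyclobutyl]methyl}-5-hydroxy-8-[(2R,3R)-3-hydroxy-2-methylbutanoyl]-6-(3-methylbut-2-en-1-yl)-4-phenyl-3,4-dihydro-2H-chromene-2,7(6H)-dione (one enol tautomer) | O=C1C[C@@H](c2ccccc2)C2=C(O)[C@](CC=C(C)C)(C[C@H]3C[C@@H](C(C)=C)C3(C)C)C(=O)C(C(=O)[C@H](C)[C@@H](C)O)=C2O1 | intermediate
24 | (3S)-3-[(2R,3R,6R)-6-{[(1R,3S)-2,2-dimethyl-3-(prop-1-en-2-yl)cyclobutyl]methyl}-5-hydroxy-2,3-dimethyl-6-(3-methylbut-2-en-1-yl)-4,7-dioxo-3,4,6,7-tetrahydro-2H-chromen-8-yl]-3-phenylpropanoic acid | C=C(C)[C@@H]1C[C@H](C[C@@]2(CC=C(C)C)C(=O)C([C@@H](CC(=O)O)c3ccccc3)=C3O[C@H](C)[C@@H](C)C(=O)C3=C2O)C1(C)C | target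

**Step count and risks**

Total steps: 16. Longest linear sequence: 12 (steps 1–4, then 9–16).

Steps most likely to fail:

Step 15. The danger is poor facial selectivity at C-6 (the relay through the silyl ether may be weak), together with slow C-allylation at the hindered carbon. The fallback sets out from 21 and replaces substrate control by catalyst control. The aryl silyl ether is cleaved (n-Bu4NF, AcOH, THF, 0 °C) to give (4S)-8-[(2R,3R)-3-[(tert-butyldimethylsilyl)oxy]-2-methylbutanoyl]-6-{[(1R,3S)-2,2-dimethyl-3-(prop-1-en-2-yl)cyclobutyl]methyl}-5,7-dihydroxy-4-phenylchroman-2-one F1. This diphenol is prenylated with Pd2(dba)3·CHCl3, a DACH-phenyl Trost ligand (both antipodes tried, the matched one kept) and the same carbonate, an asymmetric allylic dearomatisation of a phenol, to give the 5-hydroxy dienol lactone F2. Under the conditions of step 16, F2 loses its silyl group and the route is rejoined at 23.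

Step 16. The danger is cleavage of the enol lactone by fluoride or water, or acyl transfer to the freed hydroxyl, before the ring has closed. The fallback sets out from 22. Both silyl groups and the lactone are removed on purpose (n-Bu4NF, THF; then aqueous LiOH, 0 °C) to give the seco hydroxy acid F3. EDC·HCl with catalytic DMAP in CH2Cl2 at high dilution should then re-form the six-membered enol lactone on an enol oxygen next to the arm; DMAP lets the acyl group move between the two flanking oxygens, and only the isomer on the oxygen para to C-6 can close. The route is rejoined at 23, which closes to 24 in the same flask.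

Step 13. The danger is low reactivity of the acyl-deactivated, flanked ring position toward the iminium ion, or O- instead of C-attack. The fallback sets out from 18 and 19 and makes the lactone in one operation by oxidative N-heterocyclic carbene catalysis (chiral aminoindanol-derived triazolium salt, DBU, 3,3′,5,5′-tetra-tert-butyldiphenoquinone, toluene). The α,β-unsaturated acyl azolium takes up the arene by conjugate addition and acylates the neighbouring hydroxyl, so the route is rejoined at 21 and 20 is bypassed; no compound outside the list is made (F0).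

Further compounds
F1 | step 15 | (4S)-8-[(2R,3R)-3-[(tert-butyldimethylsilyl)oxy]-2-methylbutanoyl]-6-{[(1R,3S)-2,2-dimethyl-3-(prop-1-en-2-yl)cyclobutyl]methyl}-5,7-dihydroxy-4-phenylchroman-2-one | O=C1C[C@@H](c2ccccc2)c2c(O)c(C[C@H]3C[C@@H](C(C)=C)C3(C)C)c(O)c(C(=O)[C@H](C)[C@@H](C)O[Si](C)(C)C(C)(C)C)c2O1
F2 | step 15 | (4S,6S)-8-[(2R,3R)-3-[(tert-butyldimethylsilyl)oxy]-2-methylbutanoyl]-6-{[(1R,3S)-2,2-dimethyl-3-(prop-1-en-2-yl)cyclobutyl]methyl}-5-hydroxy-6-(3-methylbut-2-en-1-yl)-4-phenyl-3,4-dihydro-2H-chromene-2,7(6H)-dione | O=C1C[C@@H](c2ccccc2)C2=C(O)[C@](CC=C(C)C)(C[C@H]3C[C@@H](C(C)=C)C3(C)C)C(=O)C(C(=O)[C@H](C)[C@@H](C)O[Si](C)(C)C(C)(C)C)=C2O1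
F3 | step 16 | (3S)-3-[(5R)-5-{[(1R,3S)-2,2-dimethyl-3-(prop-1-en-2-yl)cyclobutyl]methyl}-2,4-dihydroxy-3-[(2R,3R)-3-hydroxy-2-methylbutanoyl]-5-(3-methylbut-2-en-1-yl)-6-oxocyclohexa-1,3-dien-1-yl]-3-phenylpropanoic acid | C=C(C)[C@@H]1C[C@H](C[C@@]2(CC=C(C)C)C(=O)C([C@@H](CC(=O)O)c3ccccc3)=C(O)C(C(=O)[C@H](C)[C@@H](C)O)=C2O)C1(C)C
F0 | step 13 | none | none
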